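The numbers in the tables come from a simulation from invented constants, noise included.

Start with the easiest thing the elm run shows: its rate falls. Over the first 13 h it averages 2.58 mM/h, and over the last stretch 0.0331 mM/h, a slowing by a factor of 77.9. If the rate is first order in c(substrate), the fall of c(substrate) gives a factor of 1.55, so I put the remaining 50.2 on the coupling partner. The maple run, where the coupling partner is the limiting reagent, slows to 0.0400 mM/h after making 135 mM of target, less than the 250 mM of partner charged. So I take it that the partner has a second way out.

| flask | substrate | coupling partner | time |
|---|---|---|---|
| elm | 250 mM | 250 mM |  |
| ash | 150 mM | 150 mM |  |
| maple | 500 mM | 250 mM |  |
| alder | 1000 mM | 1000 mM | 330 h |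

- elm run (time / h: [substrate] / mM): 13: 216.5; 25: 200.1; 48: 184.0; 91: 173.9; 170: 166.7; 330: 161.4
- ash run (time / h: [substrate] / mM): 13: 138.7; 25: 132.3; 48: 125.2; 91: 120.7; 170: 114.6; 330: 112.4
- maple run (time / h: [substrate] / mM): 13: 440.2; 25: 414.3; 48: 391.0; 91: 377.4; 170: 371.3; 330: 364.9

(readings scatter by 0.8 mM)

- Overall: substrate + coupling partner -> target.
- Constant volume, constant temperature.
- The analysis sees a species whether free or bound.
- "The second partner" is coupling partner.
- An order is taken over about fifteen percent of the charge, up and down.

1. apparent order in [substrate] of the starting rate, round the charge of the elm run (the rate where two percent of its substrate have turned into target) (one fixed amount of target, the same in the runs compared)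
2. apparent order in [coupling partner] of the starting rate, round the charge of the elm run (the rate where two percent of its substrate have turned into target)
3. substrate in the alder run at 330 h, as a share of the substrate charged
4. which of these the readings show (the product binds the substrate / the second partner is lost by itself / the second partner is lost in pairs)

Suppose that coupling and loss depend on the partner in the same way. Their ratio then depends on c(substrate) and one constant, a selectivity factor in form. Call it the waste level, the c(substrate) at which partner is lost as fast as it couples. Summed over a run, the partner charged equals the partner left plus the target made plus the waste level times the logarithm of substrate charged over substrate remaining. Setting the partner left at 330 h to zero, a simplification of mine, the elm run reads 369 mM and the maple run 365 mM. The ash run reads 390 mM, but there a shift of the last reading by its scatter of 0.8 mM moves the figure by 12.7 mM, more than the 6.06 mM of the elm run. So I carry the mean of the elm and maple figures, 367 mM.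

In the alder run the charges are equal, so with the partner left at 330 h again set to zero, the substrate remaining equals the partner lost. Try the waste level itself as that amount: one round gives 368 mM, and putting this back gives 367 mM. My reckoning is therefore 36.7%.

The forecast says 35.5%, lower than mine, with orders 1 in substrate and 2 in the partner and the verdict that the second partner is lost in pairs, noting that “the tails are not exponential”.

The alder run gives 36.8%. The readings show that the second partner is lost in pairs, with orders 1.1 in substrate and 1.4 in the partner, below the forecast's 2.

    2 coupling partner ⇌ reagent dimer, settled at all times (4.320 /M)
    substrate + reagent dimer → target + coupling partner (0.2196 /M/h)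
    2 coupling partner → lost reagent (0.1717 /M/h)

Put back into the balance, with the partner left again set to zero, the alder figure gives a waste level of 368 mM. Now take the maple run at 111 h, where target reaches a quarter of the substrate charged, 125 mM: the carried waste level puts the partner lost by then at 106 mM, and so the partner left, free and in the reagent dimer together, at an estimated 19.5 mM of its 250 mM.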